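**Plan**

- Retrosynthetic cuts: the lactone O-1–C-6a bond (oxygen insertion into a cyclobutanone); then C-3–C-3a and C-2–C-6a together (ketene [2+2] onto a 2-substituted 2,3-dihydrofuran); then the benzylic C–OAr bond (releases (S)-pinocembrin); then the enol ether O–CH= bond and the CH2–C≡ bond (back to an epoxy alcohol).
- Enabling feature: the γ-lactone (O-1, C-2, C-3, C-3a, C-6a), cis-fused to the tetrahydrofuran (C-3a, O-4, C-5, C-6, C-6a), is a cyclobutanone plus one oxygen, and C-3a/C-6a are the enol ether carbons C-5/C-4 of the dihydrofuran.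
- Forward order: Sharpless resolution/epoxidation, silylation, alkynylation, Mo-catalysed cycloisomerisation (dihydrofuran ring), desilylation, Mitsunobu coupling with (S)-pinocembrin, acetylation, ketene cycloaddition (cyclobutanone ring), dechlorination, Baeyer–Villiger ring expansion (lactone ring), deacetylation.
- Stereochemistry: C-5 comes from the tartrate-controlled epoxidation. The benzylic carbon comes from the same resolution and is then inverted in the Mitsunobu step. C-3a and C-6a come from cis cycloaddition on the face anti to the C-5 side chain. Flavanone C-2 is bought in with (S)-pinocembrin.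

Key step: step 8

Assumption: (S)-pinocembrin is bought as the single (2S) enantiomer, and its chelated 5-OH is taken to be inert under Mitsunobu conditions, so that only the 7-OH is alkylated.

**Route**

Step 1
Reactants: 1 (±)-1-phenylprop-2-en-1-ol
Product: 2 (R)-[(2S)-oxiran-2-yl](phenyl)methanol (erythro epoxy alcohol)
Conditions: Ti(OiPr)4 (10 mol%), D-(−)-DIPT (15 mol%), tBuOOH (0.45 equiv), 4 Å MS, CH2Cl2, −20 °C
Reagents that add atoms: tert-butyl hydroperoxide, CC(C)(C)OO
Why: Sharpless asymmetric epoxidation run as a kinetic resolution: with D-(−)-tartrate the (S)-enantiomer of 1 should be epoxidised much faster and with erythro selectivity, which fixes the (S) epoxide carbon (future C-5) and the (R) carbinol, while the slow (R)-enantiomer stays behind and is separated; conversion is held below one half, so at most half of 1 can be used.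

Step 2
Reactants: 2 (R)-[(2S)-oxiran-2-yl](phenyl)methanol
Product: 3 tert-butyldimethyl{(R)-[(2S)-oxiran-2-yl](phenyl)methoxy}silane
Conditions: TBSCl, imidazole, DMF, rt
Reagents that add atoms: tert-butyldimethylsilyl chloride, CC(C)(C)[Si](C)(C)Cl
Why: Standard silylation of a secondary alcohol, which removes the acidic proton before the organolithium step and later keeps the benzylic oxygen out of the cycloisomerisation.

Step 3
Reactants: 3 tert-butyldimethyl{(R)-[(2S)-oxiran-2-yl](phenyl)methoxy}silane; 4 ethynyltrimethylsilane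
Product: 6 (1R,2S)-1-[(tert-butyldimethylsilyl)oxy]-1-phenylpent-4-yn-2-ol, via the C-silylated alkynol 5 (not isolated)
Conditions: 4, nBuLi, THF, −78 °C; BF3·OEt2; then 3, −78 °C; then K2CO3 (cat.), MeOH, 0 °C to rt
Reagents that add atoms: none
Why: Yamaguchi–Hirao alkynylation, in which the lithium acetylide of 4 opens the BF3-activated epoxide by SN2 attack at the unhindered terminal carbon without touching either stereocentre, followed by methanolytic cleavage of the alkynyl C–Si bond under conditions that leave the silyl ether in place.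

Step 4
Reactants: 6 (1R,2S)-1-[(tert-butyldimethylsilyl)oxy]-1-phenylpent-4-yn-2-ol
Product: 7 tert-butyl{(R)-[(2S)-2,3-dihydrofuran-2-yl](phenyl)methoxy}dimethylsilane
Conditions: Mo(CO)6 (25 mol%), Et3N, Et2O, hν (350 nm), rt
Reagents that add atoms: none
Why: Molybdenum-vinylidene cycloisomerisation of a homopropargylic alcohol: the terminal alkyne rearranges to a metal vinylidene whose electrophilic α-carbon is attacked by the free hydroxyl, giving the endocyclic enol ether under basic conditions, with no change at the stereocentres.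

Step 5
Reactants: 7 tert-butyl{(R)-[(2S)-2,3-dihydrofuran-2-yl](phenyl)methoxy}dimethylsilane
Product: 8 (R)-[(2S)-2,3-dihydrofuran-2-yl](phenyl)methanol
Conditions: TBAF, THF, 0 °C
Reagents that add atoms: none
Why: Fluoride cleavage of the silyl ether is basic and so spares the acid-labile enol ether (purification on Et3N-deactivated silica).

Step 6
Reactants: 8 (R)-[(2S)-2,3-dihydrofuran-2-yl](phenyl)methanol; 9 (S)-pinocembrin [(2S)-5,7-dihydroxy-2-phenylchroman-4-one]
Product: 10 (2S)-7-{(S)-[(2S)-2,3-dihydrofuran-2-yl](phenyl)methoxy}-5-hydroxy-2-phenylchroman-4-one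
Conditions: PPh3, DIAD (added last, dropwise), THF, 0 °C to rt
Reagents that add atoms: none
Why: Mitsunobu etherification, in which the more acidic, non-chelated 7-OH of 9 displaces the benzylic oxyphosphonium group by SN2 with inversion (R to S), under near-neutral conditions that should leave flavanone C-2 and the enol ether intact; slow addition of DIAD to excess phosphine keeps free azodicarboxylate away from the enol ether.

Step 7
Reactants: 10 (2S)-7-{(S)-[(2S)-2,3-dihydrofuran-2-yl](phenyl)methoxy}-5-hydroxy-2-phenylchroman-4-one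
Product: 11 (2S)-7-{(S)-[(2S)-2,3-dihydrofuran-2-yl](phenyl)methoxy}-4-oxo-2-phenylchroman-5-yl acetate
Conditions: Ac2O, pyridine, DMAP (cat.), CH2Cl2, rt
Reagents that add atoms: acetic anhydride, CC(=O)OC(C)=O
Why: DMAP-catalysed acylation of the chelated phenol, which removes the only acidic proton before the zinc/acid chloride step and makes ring A less electron-rich towards peracid later.

Step 8
Reactants: 11 (2S)-7-{(S)-[(2S)-2,3-dihydrofuran-2-yl](phenyl)methoxy}-4-oxo-2-phenylchroman-5-yl acetate; 12 trichloroacetyl chloride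
Product: 14 (1S,3S,5R)-3-{(S)-{[(2S)-5-acetoxy-4-oxo-2-phenylchroman-7-yl]oxy}(phenyl)methyl}-7,7-dichloro-2-oxabicyclo[3.2.0]heptan-6-one, via dichloroketene 13 (not isolated)
Conditions: 12 (slow addition), Zn(Cu), DME, Et2O, 0 °C to rt
Reagents that add atoms: none
Why: Zinc removes two chlorines from 12 to give dichloroketene 13, which adds to the enol ether C-4=C-5 of 11 in a concerted, asynchronous [2+2] cycloaddition (ketene antarafacial, alkene suprafacial); the closest known reaction is the dichloroketene cycloaddition to 2,3-dihydrofuran, dihydropyrans and glycals. The four-membered ring closes intermolecularly by two bonds, the ketene carbonyl carbon to the nucleophilic C-4 (future C-6a) and the CCl2 carbon to the oxygen-bearing C-5 (future C-3a), so the regiochemistry follows the enol ether polarity. Because the alkene reacts suprafacially the ring fusion must be cis, and the two new stereocentres (C-1 and C-5 of the bicycle) are set together by the face of approach. That face is controlled by the existing C-2 stereocentre of the dihydrofuran: the bulky aryloxy(phenyl)methyl group shields its own side, so the ketene should add anti to it and place the cyclobutanone trans to the side chain, as the target requires. The step needs chemoselectivity for the one strongly nucleophilic alkene and survival of the acid-labile enol ether; these are secured by the absence of any free OH (5-OH masked as acetate) and by DME, which takes ZnCl2 out of solution.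

Step 9
Reactants: 14 (1S,3S,5R)-3-{(S)-{[(2S)-5-acetoxy-4-oxo-2-phenylchroman-7-yl]oxy}(phenyl)methyl}-7,7-dichloro-2-oxabicyclo[3.2.0]heptan-6-one
Product: 15 (1R,3S,5R)-3-{(S)-{[(2S)-5-acetoxy-4-oxo-2-phenylchroman-7-yl]oxy}(phenyl)methyl}-2-oxabicyclo[3.2.0]heptan-6-one
Conditions: Zn dust, AcOH, rt
Reagents that add atoms: none
Why: Reductive dechlorination of an α,α-dichlorocyclobutanone through zinc enolates that acetic acid protonates faster than they can expel the β-ring oxygen; the cis ring fusion cannot epimerise, and the aryl ketone, aryl acetate and benzylic ether are not reduced at room temperature.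

Step 10
Reactants: 15 (1R,3S,5R)-3-{(S)-{[(2S)-5-acetoxy-4-oxo-2-phenylchroman-7-yl]oxy}(phenyl)methyl}-2-oxabicyclo[3.2.0]heptan-6-one
Product: 16 (2S)-4-oxo-7-{(S)-[(3aR,5S,6aR)-2-oxohexahydrofuro[3,2-b]furan-5-yl](phenyl)methoxy}-2-phenylchroman-5-yl acetate
Conditions: mCPBA (1.1 equiv), NaHCO3, CH2Cl2, 0 °C
Reagents that add atoms: 3-chloroperoxybenzoic acid, OOC(=O)c1cccc(Cl)c1
Why: Baeyer–Villiger oxidation, in which relief of four-ring strain makes the cyclobutanone react far faster than the conjugated flavanone ketone, and the more substituted bridgehead carbon (future C-6a) migrates with retention, so oxygen enters between C-2 and C-6a.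

Step 11
Reactants: 16 (2S)-4-oxo-7-{(S)-[(3aR,5S,6aR)-2-oxohexahydrofuro[3,2-b]furan-5-yl](phenyl)methoxy}-2-phenylchroman-5-yl acetate
Product: 17 (2S)-5-hydroxy-7-{(S)-[(3aR,5S,6aR)-2-oxohexahydrofuro[3,2-b]furan-5-yl](phenyl)methoxy}-2-phenylchroman-4-one (target, CNP0152032.1)
Conditions: NH4OAc, MeOH–H2O (4:1), rt
Reagents that add atoms: none
Why: Near-neutral solvolysis of a phenolic acetate activated by the ortho carbonyl, much faster than opening of the γ-lactone and too mild to open the flavanone ring or epimerise its C-2.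

**Compound list**

1 | (±)-1-phenylprop-2-en-1-ol | C=CC(O)c1ccccc1 | starting material
2 | (R)-[(2S)-oxiran-2-yl](phenyl)methanol | O[C@H](c1ccccc1)[C@@H]1CO1 | intermediate
3 | tert-butyldimethyl{(R)-[(2S)-oxiran-2-yl](phenyl)methoxy}silane | CC(C)(C)[Si](C)(C)O[C@H](c1ccccc1)[C@@H]1CO1 | intermediate
4 | ethynyltrimethylsilane | C#C[Si](C)(C)C | starting material
5 | (1R,2S)-1-[(tert-butyldimethylsilyl)oxy]-1-phenyl-5-(trimethylsilyl)pent-4-yn-2-ol | CC(C)(C)[Si](C)(C)O[C@H](c1ccccc1)[C@@H](O)CC#C[Si](C)(C)C | intermediate (not isolated)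
6 | (1R,2S)-1-[(tert-butyldimethylsilyl)oxy]-1-phenylpent-4-yn-2-ol | CC(C)(C)[Si](C)(C)O[C@H](c1ccccc1)[C@@H](O)CC#C | intermediate
7 | tert-butyl{(R)-[(2S)-2,3-dihydrofuran-2-yl](phenyl)methoxy}dimethylsilane | CC(C)(C)[Si](C)(C)O[C@H](c1ccccc1)[C@@H]1CC=CO1 | intermediate
8 | (R)-[(2S)-2,3-dihydrofuran-2-yl](phenyl)methanol | O[C@H](c1ccccc1)[C@@H]1CC=CO1 | intermediate
9 | (S)-pinocembrin, (2S)-5,7-dihydroxy-2-phenylchroman-4-one | Oc1cc(O)c2c(c1)O[C@H](c1ccccc1)CC2=O | starting material
10 | (2S)-7-{(S)-[(2S)-2,3-dihydrofuran-2-yl](phenyl)methoxy}-5-hydroxy-2-phenylchroman-4-one | C1=CC[C@@H]([C@@H](Oc3cc(O)c4c(c3)O[C@H](c3ccccc3)CC4=O)c2ccccc2)O1 | intermediate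
11 | (2S)-7-{(S)-[(2S)-2,3-dihydrofuran-2-yl](phenyl)methoxy}-4-oxo-2-phenylchroman-5-yl acetate | C1=CC[C@@H]([C@@H](Oc3cc(OC(C)=O)c4c(c3)O[C@H](c3ccccc3)CC4=O)c2ccccc2)O1 | intermediate (key-step precursor)
12 | trichloroacetyl chloride | ClC(Cl)(Cl)C(Cl)=O | starting material
13 | dichloroketene | O=C=C(Cl)Cl | intermediate (not isolated)
14 | (1S,3S,5R)-3-{(S)-{[(2S)-5-acetoxy-4-oxo-2-phenylchroman-7-yl]oxy}(phenyl)methyl}-7,7-dichloro-2-oxabicyclo[3.2.0]heptan-6-one | O=C1C(Cl)(Cl)[C@H]2O[C@H]([C@@H](Oc3cc(OC(C)=O)c4c(c3)O[C@H](c3ccccc3)CC4=O)c3ccccc3)C[C@H]21 | intermediate (key-step product)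
15 | (1R,3S,5R)-3-{(S)-{[(2S)-5-acetoxy-4-oxo-2-phenylchroman-7-yl]oxy}(phenyl)methyl}-2-oxabicyclo[3.2.0]heptan-6-one | O=C1C[C@H]2O[C@H]([C@@H](Oc3cc(OC(C)=O)c4c(c3)O[C@H](c3ccccc3)CC4=O)c3ccccc3)C[C@H]21 | intermediate
16 | (2S)-4-oxo-7-{(S)-[(3aR,5S,6aR)-2-oxohexahydrofuro[3,2-b]furan-5-yl](phenyl)methoxy}-2-phenylchroman-5-yl acetate | O=C1C[C@H]2O[C@H]([C@@H](Oc3cc(OC(C)=O)c4c(c3)O[C@H](c3ccccc3)CC4=O)c3ccccc3)C[C@H]2O1 | intermediate
17 | (2S)-5-hydroxy-7-{(S)-[(3aR,5S,6aR)-2-oxohexahydrofuro[3,2-b]furan-5-yl](phenyl)methoxy}-2-phenylchroman-4-one | O=C1C[C@H]2O[C@H]([C@@H](Oc3cc(O)c4c(c3)O[C@H](c3ccccc3)CC4=O)c3ccccc3)C[C@H]2O1 | target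

**Step count**

Total steps: 11. Longest linear sequence: 11 steps (1 to 17); compounds 4, 9 and 12 are bought.

**Steps most likely to fail**

Step 8. The ketene may approach both faces of the nearly flat dihydrofuran with poor discrimination, or the enol ether may be consumed by Lewis-acid-induced oligomerisation before it is trapped. Fallback: the order of events is changed so that the cycloaddition is run on the simple, non-polar silyl ether 7 and the flavanone is attached last. Cl3CCOCl/Zn(Cu)/DME on 7 should give (1S,3S,5R)-3-[(R)-(tert-butyldimethylsilyloxy)(phenyl)methyl]-7,7-dichloro-2-oxabicyclo[3.2.0]heptan-6-one F1, in which the larger silyloxy(phenyl)methyl group should sharpen the anti preference and any minor isomer is easier to remove. Zn/AcOH then gives (1R,3S,5R)-3-[(R)-(tert-butyldimethylsilyloxy)(phenyl)methyl]-2-oxabicyclo[3.2.0]heptan-6-one F2, and mCPBA gives (3aR,5S,6aR)-5-[(R)-(tert-butyldimethylsilyloxy)(phenyl)methyl]tetrahydrofuro[3,2-b]furan-2(3H)-one F3. HF·pyridine frees (3aR,5S,6aR)-5-[(R)-hydroxy(phenyl)methyl]tetrahydrofuro[3,2-b]furan-2(3H)-one F4. A closing Mitsunobu reaction of F4 with 9 (PPh3, DIAD, THF) inverts the carbinol and rejoins the route at 17, with no phenol protection needed.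

Step 6. Displacement at the hindered, β-oxygenated benzylic oxyphosphonium centre may be slow, so that elimination, incomplete inversion or attack of the azodicarboxylate on the enol ether takes over. Fallback: activation and substitution are separated. Alcohol 8 is converted with MsCl/Et3N (CH2Cl2, −20 °C) into (R)-[(2S)-2,3-dihydrofuran-2-yl](phenyl)methyl methanesulfonate F5, which is displaced with inversion by the cesium 7-phenoxide of 9 (1 equiv Cs2CO3, DMF, rt), a Williamson-type SN2 etherification that rejoins the route at 10.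

Step 10. The peracid may also attack the electron-rich aryl ketone or ring A, or the methylene carbon may migrate in part and give the isomeric lactone. Fallback: oxygen is inserted before dechlorination. Cycloadduct 14 is treated with H2O2 in AcOH at 0 °C; its more electrophilic dichloroketone reacts quickly and only the non-chlorinated bridgehead carbon can migrate, giving (2S)-7-{(S)-[(3aS,5S,6aR)-3,3-dichloro-2-oxohexahydrofuro[3,2-b]furan-5-yl](phenyl)methoxy}-4-oxo-2-phenylchroman-5-yl acetate F6. Zn/AcOH then removes both chlorines and rejoins the route at 16.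

**Further compounds**

F1 | step 8 | (1S,3S,5R)-3-[(R)-(tert-butyldimethylsilyloxy)(phenyl)methyl]-7,7-dichloro-2-oxabicyclo[3.2.0]heptan-6-one | O=C1C(Cl)(Cl)[C@H]2O[C@H]([C@H](O[Si](C)(C)C(C)(C)C)c3ccccc3)C[C@H]21
F2 | step 8 | (1R,3S,5R)-3-[(R)-(tert-butyldimethylsilyloxy)(phenyl)methyl]-2-oxabicyclo[3.2.0]heptan-6-one | O=C1C[C@H]2O[C@H]([C@H](O[Si](C)(C)C(C)(C)C)c3ccccc3)C[C@H]21
F3 | step 8 | (3aR,5S,6aR)-5-[(R)-(tert-butyldimethylsilyloxy)(phenyl)methyl]tetrahydrofuro[3,2-b]furan-2(3H)-one | O=C1C[C@H]2O[C@H]([C@H](O[Si](C)(C)C(C)(C)C)c3ccccc3)C[C@H]2O1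
F4 | step 8 | (3aR,5S,6aR)-5-[(R)-hydroxy(phenyl)methyl]tetrahydrofuro[3,2-b]furan-2(3H)-one | O=C1C[C@H]2O[C@H]([C@H](O)c3ccccc3)C[C@H]2O1
F5 | step 6 | (R)-[(2S)-2,3-dihydrofuran-2-yl](phenyl)methyl methanesulfonate | CS(=O)(=O)O[C@H](c1ccccc1)[C@@H]1CC=CO1
F6 | step 10 | (2S)-7-{(S)-[(3aS,5S,6aR)-3,3-dichloro-2-oxohexahydrofuro[3,2-b]furan-5-yl](phenyl)methoxy}-4-oxo-2-phenylchroman-5-yl acetate | O=C1C(Cl)(Cl)[C@H]2O[C@H]([C@@H](Oc3cc(OC(C)=O)c4c(c3)O[C@H](c3ccccc3)CC4=O)c3ccccc3)C[C@H]2O1
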